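Readings and results were computed with made-up constants; scatter was added.

In a one-step world with the gas held, substrate turns to product at a fixed fraction of itself per hour (pseudo-first-order), so percent at a given time is independent of the charge. You must decide whether the listed flasks are worth running as they stand, or whether zeta needs a longer time.

in all of them: gas 0.54 mM (held)
- autumn: substrate 5 mM; temperature −5 °C; run made earlier
- winter: substrate 7.5 mM; temperature 25 °C; run made earlier
- zeta: substrate 10 mM; temperature 50 °C; time 20 h
- epsilon: substrate 10 mM; temperature 25 °C; time 20 h
- gamma: substrate 10 mM; temperature 0 °C; time 20 h

| autumn: time / h | autumn: product / % | winter: time / h | winter: product / % |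
|---|---|---|---|
| 50.0 | 0 | 10.0 | 5.0 |
| 96.0 | 0.5 | 20.0 | 16.5 |
| 144 | 0.7 | 30.0 | 30.4 |
| 192 | 0.8 | 40.0 | 43.8 |

(standard deviation of a reading: 0.5 percentage points)

1. the flask that comes out highest in amount of product, in percent of the substrate charged, or "all alike" when all lie within 1.5 percentage points (zeta / epsilon / gamma / all alike)
2. product at the end, in percent of the substrate charged, zeta
3. product at the end, in percent of the substrate charged, epsilon
4. product at the end, in percent of the substrate charged, gamma

The winter run is not one-step, since it starts slowly and then runs straight. So carry two readings from it: the fractional rate, the part of the charge turned to product per hour on the straight stretch, and the lag, where that line meets zero.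

fractional rate = 0.0137 /h

lag = 7.91 h

My reckoning for epsilon, at winter's temperature, is the line at 20 h: 16.6%. If instead the rate held constant in mM, it would be 12.4%.

Can zeta finish in 20 h? With the same lag, the fractional rate must rise by

needed factor = 6.06

Autumn's average over its 192 h gives 4.17 × 10⁻⁵ /h, so from −5 °C to 25 °C the rate rose by

observed factor = 328

This is a rough reading, as autumn's 0.8% stands near the scatter of 0.5 percentage points, and autumn and winter differ in charge as well as in temperature, 5 mM against 7.5 mM. Still, the observed factor is far larger than the needed one, so, taking a like rise from 25 °C to 50 °C as my assumption, I would leave zeta's charge and time unchanged. Gamma, at 0 °C, lies near autumn, which read 0% after 50.0 h, so expect a trace there.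

The forecast names zeta, with 95% for zeta, 13.5% for epsilon and 0.1% for gamma, and says “the substrate should be consumed after the short gas lag, unless gas supply limits it”. Its epsilon lies below my line.

The flasks give 99.9% for zeta, 16.6% for epsilon and 0.0594% for gamma, so zeta is highest.

    substrate + coupling partner → intermediate (k = 720 /M/h, Ea = 70.0 kJ/mol)
    intermediate → product (k = 0.600 /h, Ea = 95.0 kJ/mol)
    gas ⇌ coupling partner, rate k3*(csat - [coupling partner]) (kL = 64.0 /h)
    coupling partner ⇌ dormant form (K = 9.00, k = 0.120 /h, Ea = 112 kJ/mol, ΔH = −40.0 kJ/mol)
    (constants at 50 °C)

In zeta, the substrate's half-life by the step with the coupling partner is 1.8 h at 20.0 h, much shorter than the run, and 0.048% of the charge remains as substrate at the end. At 25 °C, the fractional rate and lag give 16.6% for epsilon against 16.6%, and for the winter run recharged to 10 mM and read at 40.0 h they give 44.0% against 42.7%.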